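**Plan**

- Retrosynthesis: the C4 carbonyl of the flavanonol half is taken back to a CH2 group. Ring C of that half is then cut at C3–C4 and O1–C2, the biaryl bond C8–C3′ is cut next (Suzuki coupling), and last the pyranone ring of the flavone (chalcone cyclisation).
- Enabling feature: in the flavanonol half, O1, C8a, C4a and C4 are the heterodiene of an ortho-quinone methide of the phloroglucinol ring A. C2–C3, with its 4-oxyphenyl and oxygen substituents, is an E β-acetoxystyrene.
- Forward order: the flavone rings are made first, then the biaryl bond to an iodosalicylaldehyde, then reduction to the salicyl alcohol. The enol acetate is made separately from 4-(benzyloxy)benzaldehyde. Ring C of the flavanonol closes in the hetero-Diels–Alder step, after which C4 is oxidised and the protecting groups are removed.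
- Stereochemistry: C2 and C3 are both set in the cycloaddition, trans from the E alkene and absolute from a chiral phosphoric acid. The 2R,3S flavan becomes the 2R,3R flavanonol on C4 oxidation, with no change in geometry (the priority order at C3 changes).

Key step: step 11

Assumption: the C8–C3′ biaryl axis (one of its four ortho positions carries H) is taken as freely rotating, since the target carries no axial descriptor.
Assumption: the sense of induction of the chiral acid in step 11 cannot be predicted with certainty; the enantiomer of the acid that gives (2R,3S)-20 is chosen by trial.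
Assumption: compound 21 is carried forward as a mixture of C4 epimers (3,4-trans expected to predominate), because C4 becomes a carbonyl in step 13.

**Route**

Step 1
Reactants: 1 1-[2,4-bis(benzyloxy)-6-hydroxyphenyl]ethanone; 2 4-(benzyloxy)-3-bromobenzaldehyde
Product: 3 (E)-1-[2,4-bis(benzyloxy)-6-hydroxyphenyl]-3-[4-(benzyloxy)-3-bromophenyl]prop-2-en-1-one
Conditions: KOH (50% aq.), EtOH/THF, rt
Reagents that add atoms: none
Why: Claisen–Schmidt aldol condensation: the methyl ketone enolate adds to the non-enolisable aldehyde and E1cB dehydration gives the E enone, while the hydrogen-bonded ortho phenoxide, the benzyl ethers and the aryl bromide are inert to aqueous KOH.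

Step 2
Reactants: 3 (E)-1-[2,4-bis(benzyloxy)-6-hydroxyphenyl]-3-[4-(benzyloxy)-3-bromophenyl]prop-2-en-1-one
Product: 5 5,7-bis(benzyloxy)-2-[4-(benzyloxy)-3-bromophenyl]-4H-chromen-4-one, via flavanone 4 (not isolated)
Conditions: I2 (10 mol %), DMSO, 120 °C
Reagents that add atoms: none
Why: Iodine-catalysed oxidative cyclisation of a 2′-hydroxychalcone in DMSO: oxa-Michael closure gives flavanone 4, which is iodinated at C3 and loses HI to the flavone while DMSO reoxidises HI to I2, conditions under which benzyl ethers and the aryl bromide should be retained.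

Step 3
Reactants: 5 5,7-bis(benzyloxy)-2-[4-(benzyloxy)-3-bromophenyl]-4H-chromen-4-one
Product: 6 5,7-bis(benzyloxy)-2-[4-(benzyloxy)-3-(4,4,5,5-tetramethyl-1,3,2-dioxaborolan-2-yl)phenyl]-4H-chromen-4-one
Conditions: B2pin2, PdCl2(dppf) (5 mol %), KOAc, 1,4-dioxane, 90 °C
Reagents that add atoms: bis(pinacolato)diboron, CC1(C)OB(OC1(C)C)B1OC(C)(C)C(C)(C)O1
Why: Miyaura borylation: zerovalent palladium inserts into the only C–Br bond and acetate-assisted transmetalation with B2pin2 gives the arylboronate, KOAc being too weak a base to promote onward Suzuki coupling of the product.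

Step 4
Reactants: 7 3,5-bis(benzyloxy)phenol
Product: 9 2,4-bis(benzyloxy)-6-hydroxybenzaldehyde, via hydroxymethylphenol 8 (not isolated)
Conditions: MgCl2, Et3N, (CH2O)n, MeCN, reflux; then dilute aq. HCl
Reagents that add atoms: paraformaldehyde (as formaldehyde), C=O
Why: Magnesium-mediated ortho-formylation (Casnati–Skattebøl): the magnesium phenoxide delivers formaldehyde only to an ortho carbon to give hydroxymethylphenol 8 (as its magnesium salt), which is oxidised by hydride transfer to a second formaldehyde, and because the two ortho positions of 7 are equivalent a single aldehyde should result.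

Step 5
Reactants: 9 2,4-bis(benzyloxy)-6-hydroxybenzaldehyde
Product: 10 4,6-bis(benzyloxy)-2-hydroxy-3-iodobenzaldehyde
Conditions: NIS (1.05 equiv), TFA (cat.), MeCN, 0 °C to rt
Reagents that add atoms: N-iodosuccinimide, O=C1CCC(=O)N1I
Why: Electrophilic aromatic iodination: of the two free ring positions the one ortho to the chelated phenol and para to a benzyloxy group is the less hindered and the more activated, in line with the ortho-to-hydroxyl iodination of 2-hydroxy-4,6-dialkoxyaryl ketones, and one equivalent of NIS should stop at the monoiodide.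

Step 6
Reactants: 10 4,6-bis(benzyloxy)-2-hydroxy-3-iodobenzaldehyde; 6 5,7-bis(benzyloxy)-2-[4-(benzyloxy)-3-(4,4,5,5-tetramethyl-1,3,2-dioxaborolan-2-yl)phenyl]-4H-chromen-4-one
Product: 11 4,6-bis(benzyloxy)-3-{2-(benzyloxy)-5-[5,7-bis(benzyloxy)-4-oxo-4H-chromen-2-yl]phenyl}-2-hydroxybenzaldehyde
Conditions: Pd(OAc)2 (5 mol %), SPhos (10 mol %), K3PO4, toluene/H2O (10:1), 80 °C
Reagents that add atoms: none
Why: Suzuki–Miyaura coupling: the bulky, electron-rich SPhos ligand supports oxidative addition into the hindered, electron-rich C–I bond and reductive elimination to a biaryl with three ortho substituents, a type of bond (an iodide between two oxygenated carbons of a phloroglucinol ring joined to a flavone 3′-boronate) that is commonly made this way in 3′,8-linked biflavonoids.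

Step 7
Reactants: 11 4,6-bis(benzyloxy)-3-{2-(benzyloxy)-5-[5,7-bis(benzyloxy)-4-oxo-4H-chromen-2-yl]phenyl}-2-hydroxybenzaldehyde
Product: 12 5,7-bis(benzyloxy)-2-{4-(benzyloxy)-3-[4,6-bis(benzyloxy)-2-hydroxy-3-(hydroxymethyl)phenyl]phenyl}-4H-chromen-4-one
Conditions: NaBH4, THF/MeOH, 0 °C; pH 7 buffer work-up; used directly in step 11
Reagents that add atoms: none
Why: Borohydride reduction: the aldehyde should be reduced at 0 °C much faster than the doubly vinylogous ester carbonyl of the 5,7-dialkoxyflavone, and a neutral work-up with immediate use avoids acid-triggered ionisation of the very electron-rich salicyl alcohol.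

Step 8
Reactants: 13 4-(benzyloxy)benzaldehyde; 14 bis(pinacolato)borylmethane [2,2′-methylenebis(4,4,5,5-tetramethyl-1,3,2-dioxaborolane)]
Product: 16 (E)-2-{2-[4-(benzyloxy)phenyl]ethenyl}-4,4,5,5-tetramethyl-1,3,2-dioxaborolane, via lithiated diborylmethane 15 (not isolated)
Conditions: lithium 2,2,6,6-tetramethylpiperidide (LiTMP), THF, 0 °C; then 13, −78 °C to rt
Reagents that add atoms: none
Why: Boron–Wittig olefination: deprotonation gives the boron-stabilised carbanion 15, which adds to the aldehyde, and syn elimination of the lithium borate from the adduct gives the E alkenylboronate with the high selectivity usual for aryl aldehydes.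

Step 9
Reactants: 16 (E)-2-{2-[4-(benzyloxy)phenyl]ethenyl}-4,4,5,5-tetramethyl-1,3,2-dioxaborolane
Product: 17 potassium (E)-{2-[4-(benzyloxy)phenyl]ethenyl}trifluoroborate
Conditions: KHF2 (aq.), MeOH, rt
Reagents that add atoms: potassium hydrogen difluoride, [K+].[F-].F
Why: Conversion of a pinacol boronate into its potassium trifluoroborate by KHF2, which leaves the alkene geometry untouched and gives a crystalline salt that is the preferred partner for the next coupling.

Step 10
Reactants: 17 potassium (E)-{2-[4-(benzyloxy)phenyl]ethenyl}trifluoroborate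
Product: 18 (E)-2-[4-(benzyloxy)phenyl]ethenyl acetate
Conditions: AcOH (3 equiv), CuBr (10 mol %), DMAP (20 mol %), 4 Å MS, O2 (1 atm), MeCN, 60 °C
Reagents that add atoms: acetic acid, CC(=O)O
Why: Copper-catalysed oxidative C–O coupling of an alkenyltrifluoroborate with a carboxylic acid (Chan–Lam type): transmetalation to copper and C–O reductive elimination occur with retention of alkene geometry, so the E enol acetate should be obtained free of its Z isomer.

Step 11
Reactants: 12 5,7-bis(benzyloxy)-2-{4-(benzyloxy)-3-[4,6-bis(benzyloxy)-2-hydroxy-3-(hydroxymethyl)phenyl]phenyl}-4H-chromen-4-one; 18 (E)-2-[4-(benzyloxy)phenyl]ethenyl acetate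
Product: 20 (2R,3S)-5,7-bis(benzyloxy)-2-[4-(benzyloxy)phenyl]-8-{2-(benzyloxy)-5-[5,7-bis(benzyloxy)-4-oxo-4H-chromen-2-yl]phenyl}chroman-3-yl acetate, via ortho-quinone methide 19 (not isolated)
Conditions: TRIP [3,3′-bis(2,4,6-triisopropylphenyl)-1,1′-binaphthyl-2,2′-diyl hydrogen phosphate] (10 mol %, whichever enantiomer leads to the 2R,3S flavan), 4 Å MS, toluene, 0 °C to rt; 18 (3 equiv), 12 added slowly over several hours
Reagents that add atoms: none
Why: Proposed new method: the chiral phosphoric acid protonates the benzylic hydroxyl of 12, whose carbon has three oxygen donors ortho and para to it, and loss of water gives ortho-quinone methide 19, which stays hydrogen-bonded to the chiral phosphate; the acetoxy-bearing carbon of 18 then bonds to the methide CH2 (C3–C4) and the quinone-methide oxygen closes onto the developing 4-benzyloxybenzylic cation (O1–C2) in an asynchronous inverse-electron-demand [4+2] cycloaddition. The closest known reactions are Brønsted-acid-catalysed hetero-Diels–Alder additions of ortho-quinone methides, generated from 2-hydroxybenzyl alcohols, to styrenes, propenylbenzenes and enol ethers, which give 2-arylchromans; new here are the enol ester as dienophile, the unsubstituted methide carbon and enantiocontrol by the phosphate for that pairing. Ring C of the flavan (O1, C2, C3, C4, C4a, C8a) is closed as a six-membered ring by this [4+2] process, which amounts to a 6-endo capture of the benzylic cation by the phenolic oxygen if the addition is stepwise. C3 is set in the C–C bond-forming event by the alkene face that the phosphate-bound methide accepts, which fixes the absolute configuration, and C2 follows from suprafacial addition across the E alkene (or, if stepwise, from closure to the more stable 2,3-trans chroman, which bridging of the cation by the neighbouring acetoxy group would also favour), giving 2R,3S. The step needs 2-aryl-3-acyloxy regiochemistry, which is secured because the 4-benzyloxyphenyl group stabilises positive charge at C2 far better than the weakly donating acetoxy group could at C3, and it needs the cross-addition to outrun self-condensation of 19 through its nucleophilic C6, for which 18 is used in excess and 12 is added slowly.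

Step 12
Reactants: 20 (2R,3S)-5,7-bis(benzyloxy)-2-[4-(benzyloxy)phenyl]-8-{2-(benzyloxy)-5-[5,7-bis(benzyloxy)-4-oxo-4H-chromen-2-yl]phenyl}chroman-3-yl acetate
Product: 21 4-hydroxy derivative of 20 (C2 and C3 as in 20; C4 epimers)
Conditions: DDQ (2 equiv), CH2Cl2/H2O (18:1), rt
Reagents that add atoms: water, O
Why: DDQ benzylic oxidation: hydride abstraction at C4 gives a cation stabilised by the ortho and para oxygen atoms of ring A (the established site of oxidation of protected flavan-3-ols), which water captures, while the less activated C2–H and the benzyl ether methylenes should be left alone.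

Step 13
Reactants: 21 4-hydroxy derivative of 20 (C4 epimers)
Product: 22 (2R,3R)-5,7-bis(benzyloxy)-2-[4-(benzyloxy)phenyl]-8-{2-(benzyloxy)-5-[5,7-bis(benzyloxy)-4-oxo-4H-chromen-2-yl]phenyl}-4-oxochroman-3-yl acetate
Conditions: Dess–Martin periodinane, NaHCO3, CH2Cl2, 0 °C to rt
Reagents that add atoms: none
Why: Dess–Martin oxidation of the secondary benzylic alcohol to the aryl ketone under buffered, near-neutral conditions that neither enolise C3 nor open ring C, with both C4 epimers converging on one ketone.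

Step 14
Reactants: 22 (2R,3R)-5,7-bis(benzyloxy)-2-[4-(benzyloxy)phenyl]-8-{2-(benzyloxy)-5-[5,7-bis(benzyloxy)-4-oxo-4H-chromen-2-yl]phenyl}-4-oxochroman-3-yl acetate
Product: 23 (2R,3R)-5,7-bis(benzyloxy)-2-[4-(benzyloxy)phenyl]-8-{2-(benzyloxy)-5-[5,7-bis(benzyloxy)-4-oxo-4H-chromen-2-yl]phenyl}-3-hydroxychroman-4-one
Conditions: HCl (1.25 M in MeOH), CH2Cl2, rt to 35 °C
Reagents that add atoms: none
Why: Acid-catalysed transesterification with methanol removes the acetate without base, so that the retro-oxa-Michael ring opening and C2/C3 epimerisation to which flavanonols are prone under alkaline conditions are avoided, and the 2,3-trans isomer is in any case the more stable one.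

Step 15
Reactants: 23 (2R,3R)-5,7-bis(benzyloxy)-2-[4-(benzyloxy)phenyl]-8-{2-(benzyloxy)-5-[5,7-bis(benzyloxy)-4-oxo-4H-chromen-2-yl]phenyl}-3-hydroxychroman-4-one
Product: 24 (2R,3R)-3,5,7-trihydroxy-2-(4-hydroxyphenyl)-8-[2-hydroxy-5-(5,7-dihydroxy-4-oxo-4H-chromen-2-yl)phenyl]chroman-4-one (CNP0374521.1)
Conditions: H2 (1 atm), 10% Pd/C, THF/MeOH, rt
Reagents that add atoms: none
Why: Catalytic hydrogenolysis cleaves all six benzyl aryl ethers, while the flavone C2–C3 double bond, the aryl ketone and the benzylic C2–O bond of the flavanonol normally survive these mild conditions in flavonoid deprotections.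

**Compound list**

1 | 1-[2,4-bis(benzyloxy)-6-hydroxyphenyl]ethanone | CC(=O)c1c(O)cc(OCc9ccccc9)cc1OCc9ccccc9 | starting material
2 | 4-(benzyloxy)-3-bromobenzaldehyde | O=Cc1ccc(OCc9ccccc9)c(Br)c1 | starting material
3 | (E)-1-[2,4-bis(benzyloxy)-6-hydroxyphenyl]-3-[4-(benzyloxy)-3-bromophenyl]prop-2-en-1-one | O=C(/C=C/c1ccc(OCc9ccccc9)c(Br)c1)c1c(O)cc(OCc9ccccc9)cc1OCc9ccccc9 | intermediate
4 | racemic 5,7-bis(benzyloxy)-2-[4-(benzyloxy)-3-bromophenyl]chroman-4-one (flavanone, formed in the flask, not isolated) | O=C1CC(c2ccc(OCc9ccccc9)c(Br)c2)Oc2cc(OCc9ccccc9)cc(OCc9ccccc9)c12 | intermediate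
5 | 5,7-bis(benzyloxy)-2-[4-(benzyloxy)-3-bromophenyl]-4H-chromen-4-one | O=c1cc(-c2ccc(OCc9ccccc9)c(Br)c2)oc2cc(OCc9ccccc9)cc(OCc9ccccc9)c12 | intermediate
6 | 5,7-bis(benzyloxy)-2-[4-(benzyloxy)-3-(4,4,5,5-tetramethyl-1,3,2-dioxaborolan-2-yl)phenyl]-4H-chromen-4-one | O=c1cc(-c2ccc(OCc9ccccc9)c(B3OC(C)(C)C(C)(C)O3)c2)oc2cc(OCc9ccccc9)cc(OCc9ccccc9)c12 | intermediate
7 | 3,5-bis(benzyloxy)phenol | Oc1cc(OCc9ccccc9)cc(OCc9ccccc9)c1 | starting material
8 | 3,5-bis(benzyloxy)-2-(hydroxymethyl)phenol (as its magnesium phenoxide, formed in the flask, not isolated) | OCc1c(O)cc(OCc9ccccc9)cc1OCc9ccccc9 | intermediate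
9 | 2,4-bis(benzyloxy)-6-hydroxybenzaldehyde | O=Cc1c(O)cc(OCc9ccccc9)cc1OCc9ccccc9 | intermediate
10 | 4,6-bis(benzyloxy)-2-hydroxy-3-iodobenzaldehyde | O=Cc1c(O)c(I)c(OCc9ccccc9)cc1OCc9ccccc9 | intermediate
11 | 4,6-bis(benzyloxy)-3-{2-(benzyloxy)-5-[5,7-bis(benzyloxy)-4-oxo-4H-chromen-2-yl]phenyl}-2-hydroxybenzaldehyde | O=Cc1c(O)c(-c2cc(-c3cc(=O)c4c(OCc9ccccc9)cc(OCc9ccccc9)cc4o3)ccc2OCc9ccccc9)c(OCc9ccccc9)cc1OCc9ccccc9 | intermediate
12 | 5,7-bis(benzyloxy)-2-{4-(benzyloxy)-3-[4,6-bis(benzyloxy)-2-hydroxy-3-(hydroxymethyl)phenyl]phenyl}-4H-chromen-4-one | OCc1c(O)c(-c2cc(-c3cc(=O)c4c(OCc9ccccc9)cc(OCc9ccccc9)cc4o3)ccc2OCc9ccccc9)c(OCc9ccccc9)cc1OCc9ccccc9 | intermediate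
13 | 4-(benzyloxy)benzaldehyde | O=Cc1ccc(OCc9ccccc9)cc1 | starting material
14 | bis(pinacolato)borylmethane [2,2′-methylenebis(4,4,5,5-tetramethyl-1,3,2-dioxaborolane)] | CC1(C)OB(CB2OC(C)(C)C(C)(C)O2)OC1(C)C | starting material
15 | lithio-bis(4,4,5,5-tetramethyl-1,3,2-dioxaborolan-2-yl)methane (formed in the flask, not isolated) | [Li]C(B1OC(C)(C)C(C)(C)O1)B1OC(C)(C)C(C)(C)O1 | intermediate
16 | (E)-2-{2-[4-(benzyloxy)phenyl]ethenyl}-4,4,5,5-tetramethyl-1,3,2-dioxaborolane | CC1(C)OB(/C=C/c2ccc(OCc9ccccc9)cc2)OC1(C)C | intermediate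
17 | potassium (E)-{2-[4-(benzyloxy)phenyl]ethenyl}trifluoroborate | [K+].F[B-](F)(F)/C=C/c1ccc(OCc9ccccc9)cc1 | intermediate
18 | (E)-2-[4-(benzyloxy)phenyl]ethenyl acetate | CC(=O)O/C=C/c1ccc(OCc9ccccc9)cc1 | intermediate
19 | 3,5-bis(benzyloxy)-2-{2-(benzyloxy)-5-[5,7-bis(benzyloxy)-4-oxo-4H-chromen-2-yl]phenyl}-6-methylidenecyclohexa-2,4-dien-1-one (ortho-quinone methide, formed in the flask, not isolated) | C=C1C(=O)C(-c2cc(-c3cc(=O)c4c(OCc9ccccc9)cc(OCc9ccccc9)cc4o3)ccc2OCc9ccccc9)=C(OCc9ccccc9)C=C1OCc9ccccc9 | intermediate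
20 | (2R,3S)-5,7-bis(benzyloxy)-2-[4-(benzyloxy)phenyl]-8-{2-(benzyloxy)-5-[5,7-bis(benzyloxy)-4-oxo-4H-chromen-2-yl]phenyl}chroman-3-yl acetate | C1c2c(OCc9ccccc9)cc(OCc9ccccc9)c(-c3cc(-c4cc(=O)c5c(OCc9ccccc9)cc(OCc9ccccc9)cc5o4)ccc3OCc9ccccc9)c2O[C@H](c2ccc(OCc9ccccc9)cc2)[C@H]1OC(C)=O | intermediate
21 | 4-hydroxy derivative of 20: 5,7-bis(benzyloxy)-2-[4-(benzyloxy)phenyl]-8-{2-(benzyloxy)-5-[5,7-bis(benzyloxy)-4-oxo-4H-chromen-2-yl]phenyl}-4-hydroxychroman-3-yl acetate, C2 and C3 as in 20, C4 epimers (C4 left unassigned) | OC1c2c(OCc9ccccc9)cc(OCc9ccccc9)c(-c3cc(-c4cc(=O)c5c(OCc9ccccc9)cc(OCc9ccccc9)cc5o4)ccc3OCc9ccccc9)c2O[C@H](c2ccc(OCc9ccccc9)cc2)[C@H]1OC(C)=O | intermediate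
22 | (2R,3R)-5,7-bis(benzyloxy)-2-[4-(benzyloxy)phenyl]-8-{2-(benzyloxy)-5-[5,7-bis(benzyloxy)-4-oxo-4H-chromen-2-yl]phenyl}-4-oxochroman-3-yl acetate | O=C1c2c(OCc9ccccc9)cc(OCc9ccccc9)c(-c3cc(-c4cc(=O)c5c(OCc9ccccc9)cc(OCc9ccccc9)cc5o4)ccc3OCc9ccccc9)c2O[C@H](c2ccc(OCc9ccccc9)cc2)[C@H]1OC(C)=O | intermediate
23 | (2R,3R)-5,7-bis(benzyloxy)-2-[4-(benzyloxy)phenyl]-8-{2-(benzyloxy)-5-[5,7-bis(benzyloxy)-4-oxo-4H-chromen-2-yl]phenyl}-3-hydroxychroman-4-one | O=C1c2c(OCc9ccccc9)cc(OCc9ccccc9)c(-c3cc(-c4cc(=O)c5c(OCc9ccccc9)cc(OCc9ccccc9)cc5o4)ccc3OCc9ccccc9)c2O[C@H](c2ccc(OCc9ccccc9)cc2)[C@H]1O | intermediate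
24 | (2R,3R)-3,5,7-trihydroxy-2-(4-hydroxyphenyl)-8-[2-hydroxy-5-(5,7-dihydroxy-4-oxo-4H-chromen-2-yl)phenyl]chroman-4-one | O=C1c2c(O)cc(O)c(-c3cc(-c4cc(=O)c5c(O)cc(O)cc5o4)ccc3O)c2O[C@H](c2ccc(O)cc2)[C@H]1O | target

**Step count**

Total: 15 steps. Longest linear sequence: 10 steps (steps 1, 2, 3, 6, 7, 11, 12, 13, 14, 15).

**Steps most likely to fail**

1. Step 11 (proposed new method). The enol ester is a weak nucleophile, so self-condensation of the quinone methide by Friedel–Crafts attack through C6 of a second molecule may outrun the cross-addition. Facial discrimination of a dienophile that cannot hydrogen-bond to the phosphate may also be poor. The fallback is the chalcone epoxide route to flavanonols, all known chemistry; it sets out from 1 (using 6 and 13) and returns at 23. Ketone 1 is iodinated ortho to the phenol (NIS, TFA cat., MeCN) to give 1-[4,6-bis(benzyloxy)-2-hydroxy-3-iodophenyl]ethanone F1. This is coupled with boronate 6 under the conditions of step 6 to give the biaryl ketone F2. The phenol is masked (MOMCl, NaH, DMF) as the methoxymethyl ether F3. Claisen–Schmidt condensation with 13 (KOH, EtOH/THF) gives the E chalcone F4. Juliá–Colonna epoxidation (poly-L-leucine, urea–H2O2, DBU, THF) should give the (αR,βS)-epoxy ketone F5. HCl in MeOH/THF at 50 °C then removes the methoxymethyl group, and the freed phenol opens the epoxide at the benzylic carbon with inversion, closing ring C to the 2R,3R flavanonol 23. Steps 12 to 14 are then not needed and only step 15 remains.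

2. Step 12. The C4 cation may be bridged by the neighbouring acetate, so that the acyl group migrates to O4 on hydrolysis; hydride abstraction may also compete at C2, or oxidation may run on unevenly. The fallback swaps the ester for a non-participating silyl ether before oxidation; it sets out from 20 and returns at 23. The acetate is removed at the flavan stage, where no ketone is present (K2CO3, MeOH/THF), to give the flavan-3-ol F6. Silylation (TBSOTf, 2,6-lutidine, CH2Cl2) gives the 3-O-TBS ether F7. DDQ in wet CH2Cl2 then gives the 4-hydroxy compound F8, and Dess–Martin oxidation gives the 3-silyloxy ketone F9. HF·pyridine in THF frees the 3-hydroxyl to give 23, which also makes step 14 unnecessary.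

3. Step 7. Hydride may add to the flavone enone, and the salicyl alcohol may ionise and self-condense during isolation. The fallback reduces the aldehyde before the flavone is attached and carries the diol through the coupling in masked form; it sets out from 10 and returns at 12. Reduction of 10 (NaBH4, MeOH, 0 °C) gives the iodo salicyl alcohol F10. Both hydroxyls are tied up (tBu2Si(OTf)2, 2,6-lutidine, CH2Cl2) as the cyclic di-tert-butylsilylene F11. Suzuki coupling with 6 as in step 6 gives the silylene-protected biaryl F12. Buffered fluoride (TBAF/AcOH, THF, 0 °C) then releases 12 under non-acidic conditions just before step 11.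

**Further compounds**

F1 | step 11 | 1-[4,6-bis(benzyloxy)-2-hydroxy-3-iodophenyl]ethanone | CC(=O)c1c(O)c(I)c(OCc9ccccc9)cc1OCc9ccccc9
F2 | step 11 | 1-(4,6-bis(benzyloxy)-3-{2-(benzyloxy)-5-[5,7-bis(benzyloxy)-4-oxo-4H-chromen-2-yl]phenyl}-2-hydroxyphenyl)ethanone | CC(=O)c1c(O)c(-c2cc(-c3cc(=O)c4c(OCc9ccccc9)cc(OCc9ccccc9)cc4o3)ccc2OCc9ccccc9)c(OCc9ccccc9)cc1OCc9ccccc9
F3 | step 11 | 1-(4,6-bis(benzyloxy)-3-{2-(benzyloxy)-5-[5,7-bis(benzyloxy)-4-oxo-4H-chromen-2-yl]phenyl}-2-(methoxymethoxy)phenyl)ethanone | CC(=O)c1c(OCOC)c(-c2cc(-c3cc(=O)c4c(OCc9ccccc9)cc(OCc9ccccc9)cc4o3)ccc2OCc9ccccc9)c(OCc9ccccc9)cc1OCc9ccccc9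
F4 | step 11 | (E)-1-(4,6-bis(benzyloxy)-3-{2-(benzyloxy)-5-[5,7-bis(benzyloxy)-4-oxo-4H-chromen-2-yl]phenyl}-2-(methoxymethoxy)phenyl)-3-[4-(benzyloxy)phenyl]prop-2-en-1-one | O=C(/C=C/c6ccc(OCc9ccccc9)cc6)c1c(OCOC)c(-c2cc(-c3cc(=O)c4c(OCc9ccccc9)cc(OCc9ccccc9)cc4o3)ccc2OCc9ccccc9)c(OCc9ccccc9)cc1OCc9ccccc9
F5 | step 11 | (4,6-bis(benzyloxy)-3-{2-(benzyloxy)-5-[5,7-bis(benzyloxy)-4-oxo-4H-chromen-2-yl]phenyl}-2-(methoxymethoxy)phenyl){(2R,3S)-3-[4-(benzyloxy)phenyl]oxiran-2-yl}methanone | O=C([C@@H]6O[C@H]6c7ccc(OCc9ccccc9)cc7)c1c(OCOC)c(-c2cc(-c3cc(=O)c4c(OCc9ccccc9)cc(OCc9ccccc9)cc4o3)ccc2OCc9ccccc9)c(OCc9ccccc9)cc1OCc9ccccc9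
F6 | step 12 | (2R,3S)-5,7-bis(benzyloxy)-2-[4-(benzyloxy)phenyl]-8-{2-(benzyloxy)-5-[5,7-bis(benzyloxy)-4-oxo-4H-chromen-2-yl]phenyl}chroman-3-ol | C1c2c(OCc9ccccc9)cc(OCc9ccccc9)c(-c3cc(-c4cc(=O)c5c(OCc9ccccc9)cc(OCc9ccccc9)cc5o4)ccc3OCc9ccccc9)c2O[C@H](c2ccc(OCc9ccccc9)cc2)[C@H]1O
F7 | step 12 | 3-O-tert-butyldimethylsilyl ether of F6 | C1c2c(OCc9ccccc9)cc(OCc9ccccc9)c(-c3cc(-c4cc(=O)c5c(OCc9ccccc9)cc(OCc9ccccc9)cc5o4)ccc3OCc9ccccc9)c2O[C@H](c2ccc(OCc9ccccc9)cc2)[C@H]1O[Si](C)(C)C(C)(C)C
F8 | step 12 | 4-hydroxy derivative of F7 (C4 epimers, C4 left unassigned) | OC1c2c(OCc9ccccc9)cc(OCc9ccccc9)c(-c3cc(-c4cc(=O)c5c(OCc9ccccc9)cc(OCc9ccccc9)cc5o4)ccc3OCc9ccccc9)c2O[C@H](c2ccc(OCc9ccccc9)cc2)[C@H]1O[Si](C)(C)C(C)(C)C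
F9 | step 12 | (2R,3R)-5,7-bis(benzyloxy)-2-[4-(benzyloxy)phenyl]-8-{2-(benzyloxy)-5-[5,7-bis(benzyloxy)-4-oxo-4H-chromen-2-yl]phenyl}-3-(tert-butyldimethylsilyloxy)chroman-4-one | O=C1c2c(OCc9ccccc9)cc(OCc9ccccc9)c(-c3cc(-c4cc(=O)c5c(OCc9ccccc9)cc(OCc9ccccc9)cc5o4)ccc3OCc9ccccc9)c2O[C@H](c2ccc(OCc9ccccc9)cc2)[C@H]1O[Si](C)(C)C(C)(C)C
F10 | step 7 | 3,5-bis(benzyloxy)-2-(hydroxymethyl)-6-iodophenol | OCc1c(O)c(I)c(OCc9ccccc9)cc1OCc9ccccc9
F11 | step 7 | 5,7-bis(benzyloxy)-2,2-di-tert-butyl-8-iodo-4H-1,3,2-benzodioxasiline | CC(C)(C)[Si]1(C(C)(C)C)OCc2c(O1)c(I)c(OCc9ccccc9)cc2OCc9ccccc9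
F12 | step 7 | 5,7-bis(benzyloxy)-2-{4-(benzyloxy)-3-[5,7-bis(benzyloxy)-2,2-di-tert-butyl-4H-1,3,2-benzodioxasilin-8-yl]phenyl}-4H-chromen-4-one | CC(C)(C)[Si]1(C(C)(C)C)OCc2c(O1)c(-c3cc(-c4cc(=O)c5c(OCc9ccccc9)cc(OCc9ccccc9)cc5o4)ccc3OCc9ccccc9)c(OCc9ccccc9)cc2OCc9ccccc9
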